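Locants: ring A (oxane) O1, C2 (CH3, carries ring B), C3 (OAc), C4, C5 (Br), C6 (two CH3); ring B (cyclohexane) C1' (on C2), C2', C3' (Br), C4' (CH3, Cl), C5', C6' (OH).
Feature used: both halogens of ring B can come from one olefin, C3'=C4' with the CH3 on C4', which lies away from the contiguous triad C2/C1'/C6'. The triad is therefore built on an open chain, and ring B is closed at that olefin by ring-closing metathesis of a C1' allyl arm and a C6' methallyl arm (an octa-1,7-diene).
Triad: asymmetric epoxidation (C2), anti opening of the epoxide by an allyl copper reagent (C1'), matched asymmetric methallylboration of the C6' aldehyde (C6'); the C2/C3 diol travels as an acetonide.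
Ring B is formed first (step 10). Br and Cl are trans-diequatorial on the chair anchored by C2, where plain BrCl addition would prefer the diaxial pair, so the olefin is converted stereospecifically: cis-diol on the open face, cyclic sulfate, bromide with inversion at C3', chloride with bromine-assisted retention at C4'.
Ring A is formed last, when no other olefin is left: C3–C4 by chelation-controlled allylation of the C2 hydroxy aldehyde, C5=C6 by cross-metathesis, acetate, 6-endo bromoetherification (O1–C6, C5–Br), desilylation.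

Key step: step 10

Remark: the SMILES decodes as 2S,3S,5S,1'S,3'R,4'R,6'R. On ring B the groups on C1' (C2), C3' (Br), C4' (CH3) and C6' (O) share one face ("upper") and Cl lies on the other. With C2 equatorial, Br and Cl are equatorial, and the C4' CH3 and the C6' oxygen are axial.

Step 1
Reactants: 1 2-[(tert-butyldimethylsilyl)oxy]acetaldehyde; 2 ethyl 2-(triphenyl-λ5-phosphanylidene)propanoate
Product: 3 ethyl (E)-4-[(tert-butyldimethylsilyl)oxy]-2-methylbut-2-enoate
Conditions: CH2Cl2, rt
Reagents that add atoms: none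
Why: Wittig olefination with a stabilised α-methyl ylide is reliably E-selective, which puts the ester carbon (future C3) trans to the CH2OTBS carbon (future C6') across the future C2–C1' bond.

Step 2
Reactants: 3 ethyl (E)-4-[(tert-butyldimethylsilyl)oxy]-2-methylbut-2-enoate
Product: 4 (E)-4-[(tert-butyldimethylsilyl)oxy]-2-methylbut-2-en-1-ol
Conditions: iBu2AlH (2.5 equiv), CH2Cl2, −78 °C; aq. potassium sodium tartrate
Reagents that add atoms: none
Why: Reduction of an enoate with two hydride equivalents of iBu2AlH at low temperature stops cleanly at the allylic alcohol without touching the olefin geometry or the silyl ether.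

Step 3
Reactants: 4 (E)-4-[(tert-butyldimethylsilyl)oxy]-2-methylbut-2-en-1-ol
Product: 5 [(2R,3R)-3-{[(tert-butyldimethylsilyl)oxy]methyl}-2-methyloxiran-2-yl]methanol
Conditions: Ti(OiPr)4 (10 mol %), D-(−)-diisopropyl tartrate (12 mol %), t-BuOOH, 4 Å molecular sieves, CH2Cl2, −20 °C
Reagents that add atoms: tert-butyl hydroperoxide, CC(C)(C)OO
Why: Katsuki–Sharpless asymmetric epoxidation of an E-trisubstituted primary allylic alcohol: the D-(−)-tartrate titanium complex delivers oxygen to the face that gives the (2R,3R)-epoxide, which fixes C2 absolutely, and the syn addition to the E olefin fixes the C1' carbon relative to it.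

Step 4
Reactants: 5 [(2R,3R)-3-{[(tert-butyldimethylsilyl)oxy]methyl}-2-methyloxiran-2-yl]methanol; 6 allylmagnesium bromide
Product: 7 (2S,3S)-3-{[(tert-butyldimethylsilyl)oxy]methyl}-2-methylhex-5-ene-1,2-diol
Conditions: 6 (3.5 equiv), CuBr·SMe2 (15 mol %), Et2O/THF, −40 to 0 °C
Reagents that add atoms: none
Why: Copper-catalysed SN2 opening of a 2,3-epoxy alcohol by an allyl Grignard reagent: C2 is fully substituted, so the allyl group enters at C1' anti to the breaking C–O bond, inverting C1' to (S) and leaving the C2–O bond and thus (2S) untouched.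

Step 5
Reactants: 7 (2S,3S)-3-{[(tert-butyldimethylsilyl)oxy]methyl}-2-methylhex-5-ene-1,2-diol
Product: 8 tert-butyldimethylsilyl ether of (2S)-2-[(4S)-2,2,4-trimethyl-1,3-dioxolan-4-yl]pent-4-en-1-ol
Conditions: Me2C(OMe)2, PPTS (cat.), CH2Cl2, rt
Reagents that add atoms: 2,2-dimethoxypropane, COC(C)(C)OC
Why: Acid-catalysed transketalisation ties the only two free hydroxyls into a five-membered acetonide, which masks the C2 hydroxyl until ring B is fully functionalised.

Step 6
Reactants: 8 tert-butyldimethylsilyl ether of (2S)-2-[(4S)-2,2,4-trimethyl-1,3-dioxolan-4-yl]pent-4-en-1-ol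
Product: 9 (2S)-2-[(4S)-2,2,4-trimethyl-1,3-dioxolan-4-yl]pent-4-en-1-ol
Conditions: Bu4NF, THF, 0 °C to rt
Reagents that add atoms: none
Why: Fluoride-induced cleavage of the primary silyl ether is selective because the acetonide and the olefin are inert to Bu4NF.

Step 7
Reactants: 9 (2S)-2-[(4S)-2,2,4-trimethyl-1,3-dioxolan-4-yl]pent-4-en-1-ol
Product: 10 (2R)-2-[(4S)-2,2,4-trimethyl-1,3-dioxolan-4-yl]pent-4-enal
Conditions: Dess–Martin periodinane, CH2Cl2, 0 °C to rt
Reagents that add atoms: none
Why: Dess–Martin oxidation works under near-neutral conditions, so the aldehyde is formed without epimerisation of the adjacent C1' stereocentre (same spatial arrangement, descriptor changed by priority only) and is used at once.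

Step 8
Reactants: 10 (2R)-2-[(4S)-2,2,4-trimethyl-1,3-dioxolan-4-yl]pent-4-enal; 11 2-methylallylmagnesium chloride
Product: 13 (4R,5S)-2-methyl-5-[(4S)-2,2,4-trimethyl-1,3-dioxolan-4-yl]octa-1,7-dien-4-ol, via diisopinocampheylborinate ester 12 (not isolated)
Conditions: (+)-Ipc2BOMe, 11, Et2O, −78 °C to rt; 10, −78 °C; NaOH, H2O2, 0 °C to rt
Reagents that add atoms: none
Why: Brown asymmetric methallylboration through a closed chair transition state: the reagent made from (−)-α-pinene attacks the aldehyde face that gives (6'R), the same face that the Felkin–Anh model favours with the dioxolanyl carbon C2 as the large group, so reagent and substrate control are matched.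

Step 9
Reactants: 13 (4R,5S)-2-methyl-5-[(4S)-2,2,4-trimethyl-1,3-dioxolan-4-yl]octa-1,7-dien-4-ol
Product: 14 (4R,5S)-4-(tert-butyldimethylsilyloxy)-2-methyl-5-[(4S)-2,2,4-trimethyl-1,3-dioxolan-4-yl]octa-1,7-diene (the metathesis precursor with its 1,2-diol masked as acetonide)
Conditions: TBSOTf, 2,6-lutidine, CH2Cl2, −20 to 0 °C
Reagents that add atoms: tert-butyldimethylsilyl triflate, CC(C)(C)[Si](C)(C)OS(=O)(=O)C(F)(F)F
Why: Silylation with the triflate and a hindered pyridine base overcomes the crowding of the C6' carbinol next to branched C1' and leaves the acetonide intact.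

Step 10
Reactants: 14 (4R,5S)-4-(tert-butyldimethylsilyloxy)-2-methyl-5-[(4S)-2,2,4-trimethyl-1,3-dioxolan-4-yl]octa-1,7-diene
Product: 15 (4S)-4-[(1S,6R)-6-(tert-butyldimethylsilyloxy)-4-methylcyclohex-3-en-1-yl]-2,2,4-trimethyl-1,3-dioxolane
Conditions: second-generation Grubbs catalyst (H2IMes)(PCy3)Cl2Ru=CHPh (5 mol %), CH2Cl2 (5 mM), 40 °C
Reagents that add atoms: none
Why: Ring-closing olefin metathesis: the ruthenium benzylidene first exchanges with the unhindered monosubstituted C3'H=CH2 terminus of the allyl arm, the new alkylidene adds intramolecularly to the 1,1-disubstituted olefin of the methallyl arm to give a ruthenacyclobutane, and cycloreversion delivers the C3'=C4' bond and Ru=CH2, which carries the chain with loss of ethylene. The closest known reaction type is the closure of octa-1,7-dienes that hold one 1,1-disubstituted end to 1-methylcyclohexenes with N-heterocyclic-carbene ruthenium catalysts. Ring B closes by union of the two olefin termini of arms that sit on the vicinal carbons C1' and C6', a six-membered closure that is fast and is driven by escape of ethylene. No stereocentre is formed, and C2, C1' and C6' are sp3 carbons with no path to epimerisation under these neutral conditions, so the triad passes unchanged into the ring, where C2 and OTBS end up cis. The step needs only chemoselectivity for cyclisation over intermolecular metathesis and over double-bond migration; the 1,7-spacing, the branching at C1' and C6' that holds the arms gauche and the dilution secure the first, and a short time at 40 °C with fresh catalyst secures the second. Acetonide and silyl ether offer no donor that binds ruthenium.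

Step 11
Reactants: 15 (4S)-4-[(1S,6R)-6-(tert-butyldimethylsilyloxy)-4-methylcyclohex-3-en-1-yl]-2,2,4-trimethyl-1,3-dioxolane
Product: 16 (1R,2S,4S,5R)-5-(tert-butyldimethylsilyloxy)-1-methyl-4-[(4S)-2,2,4-trimethyl-1,3-dioxolan-4-yl]cyclohexane-1,2-diol (3'S,4'R; both OH on the lower face)
Conditions: K2OsO2(OH)4 (3 mol %), NMO, acetone/H2O, rt
Reagents that add atoms: N-methylmorpholine N-oxide, C[N+]1([O-])CCOCC1; water, O
Why: Upjohn syn-dihydroxylation: osmium tetroxide adds to the ring-B face opposite to the cis-related equatorial dioxolanyl and axial OTBS groups, so both new C–O bonds lie on the lower face (3'S,4'R) and the C4' methyl is pushed to the upper face that it occupies in the target.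

Step 12
Reactants: 16 cis-3',4'-diol
Product: 18 3',4'-cyclic sulfate of 16, via cyclic sulfite 17 (not isolated)
Conditions: SOCl2, Et3N, CH2Cl2, 0 °C; RuCl3·xH2O (1 mol %), NaIO4, MeCN/CH2Cl2/H2O, 0 °C
Reagents that add atoms: thionyl chloride, O=S(Cl)Cl; sodium periodate, [Na+].[O-]I(=O)(=O)=O
Why: Cyclic sulfate synthesis by sulfite formation followed by ruthenium tetroxide oxidation changes only the O–H bonds, so 3'S and 4'R are kept, and nothing else in the molecule is oxidisable now that no olefin is left.

Step 13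
Reactants: 18 3',4'-cyclic sulfate
Product: 20 (1R,2R,4S,5R)-2-bromo-5-(tert-butyldimethylsilyloxy)-1-methyl-4-[(4S)-2,2,4-trimethyl-1,3-dioxolan-4-yl]cyclohexan-1-ol (3'R,4'R), via lithium sulfate monoester 19 (not isolated)
Conditions: LiBr, THF, 50 °C; H2SO4 (cat.), H2O (1 equiv), THF, rt
Reagents that add atoms: lithium bromide, [Li+].[Br-]
Why: Nucleophilic opening of a cyclic sulfate: bromide can only attack the secondary C3', whose C–O bond is axial in the chair anchored by the equatorial dioxolanyl group, so it enters from the upper face with inversion (3'R, equatorial Br), and the tertiary sulfate monoester is then hydrolysed at sulfur with catalytic acid and one equivalent of water, conditions that spare acetonide and silyl ether and keep 4'R.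

Step 14
Reactants: 20 trans-diequatorial bromohydrin (3'R,4'R)
Product: 21 (4S)-4-[(1'S,3'R,4'R,6'R)-3'-bromo-4'-chloro-4'-methyl-6'-(tert-butyldimethylsilyloxy)cyclohexyl]-2,2,4-trimethyl-1,3-dioxolane (ring-B locants of the overview)
Conditions: 1-chloro-N,N,2-trimethylprop-1-en-1-amine, CH2Cl2, 0 °C to rt
Reagents that add atoms: 1-chloro-N,N,2-trimethylprop-1-en-1-amine, CC(C)=C(Cl)N(C)C
Why: Deoxychlorination of a tertiary alcohol with the Ghosez chloroenamine under neutral conditions: the O-imidoyl leaving group ionises with help from the vicinal C3' bromine, the bridged cation is closed on its upper face by that bromine and by the syn-axial C6' OTBS, and chloride therefore returns at the more substituted C4' from the lower face that the oxygen left (retention, 4'R), the classical neighbouring-bromine outcome.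

Step 15
Reactants: 21 bromochloride acetonide
Product: 22 (2S)-2-[(1'S,3'R,4'R,6'R)-3'-bromo-4'-chloro-4'-methyl-6'-(tert-butyldimethylsilyloxy)cyclohexyl]propane-1,2-diol
Conditions: AcOH/THF/H2O, 40 °C
Reagents that add atoms: none
Why: Mild aqueous acid hydrolyses the acetonide, while the hindered secondary silyl ether survives and the tertiary chloride is protected from solvolysis by the inductive effect of the neighbouring bromine.

Step 16
Reactants: 22 bromochloride 1,2-diol
Product: 23 (2S)-2-[(1'S,3'R,4'R,6'R)-3'-bromo-4'-chloro-4'-methyl-6'-(tert-butyldimethylsilyloxy)cyclohexyl]-2-hydroxypropanal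
Conditions: SO3·pyridine, DMSO, Et3N, CH2Cl2, 0 °C
Reagents that add atoms: none
Why: Parikh–Doering oxidation converts only the primary alcohol since the tertiary C2 hydroxyl has no carbinol hydrogen, and an activated-DMSO oxidant avoids the glycol cleavage that iodine- or metal-based oxidants could cause.

Step 17
Reactants: 23 C2 hydroxy aldehyde; 24 allyltributylstannane
Product: 25 (2S,3S)-2-[(1'S,3'R,4'R,6'R)-3'-bromo-4'-chloro-4'-methyl-6'-(tert-butyldimethylsilyloxy)cyclohexyl]hex-5-ene-2,3-diol
Conditions: MgBr2·OEt2 (3 equiv), 24, CH2Cl2, −78 to −20 °C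
Reagents that add atoms: none
Why: Chelation-controlled allylstannane addition (Cram chelate model): MgBr2 binds the aldehyde oxygen and the C2 hydroxyl oxygen in a five-membered chelate, and the allyl group attacks from the side of the small C2 methyl group instead of ring B, which gives (3S), while the mild stannane leaves the alkyl halides alone.

Step 18
Reactants: 25 homoallylic diol; 26 2-methylbut-2-ene
Product: 27 (2S,3S)-2-[(1'S,3'R,4'R,6'R)-3'-bromo-4'-chloro-4'-methyl-6'-(tert-butyldimethylsilyloxy)cyclohexyl]-6-methylhept-5-ene-2,3-diol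
Conditions: second-generation Grubbs catalyst (H2IMes)(PCy3)Cl2Ru=CHPh (5 mol %), 26/CH2Cl2, 35 °C, sealed vessel
Reagents that add atoms: none
Why: Olefin cross-metathesis of a terminal olefin with excess 2-methylbut-2-ene installs the isopropylidene terminus that a prenyl metal reagent could not deliver regioselectively, and no other olefin is left in the molecule to compete.

Step 19
Reactants: 27 prenyl diol
Product: 28 (2S,3S)-2-[(1'S,3'R,4'R,6'R)-3'-bromo-4'-chloro-4'-methyl-6'-(tert-butyldimethylsilyloxy)cyclohexyl]-2-hydroxy-6-methylhept-5-en-3-yl acetate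
Conditions: Ac2O, pyridine, DMAP (cat.), CH2Cl2, 0 °C to rt
Reagents that add atoms: acetic anhydride, CC(=O)OC(C)=O
Why: Acylation with DMAP catalysis takes place only at the secondary C3 hydroxyl because the tertiary C2 hydroxyl is far slower, and it removes the C3 oxygen as a competing nucleophile for the next step.

Step 20
Reactants: 28 hydroxy acetate
Product: 29 (2S,3S,5S)-5-bromo-2-[(1'S,3'R,4'R,6'R)-3'-bromo-4'-chloro-4'-methyl-6'-(tert-butyldimethylsilyloxy)cyclohexyl]-2,6,6-trimethyloxan-3-yl acetate
Conditions: 2,4,4,6-tetrabromocyclohexa-2,5-dien-1-one, MeNO2, 0 °C to rt, dark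
Reagents that add atoms: 2,4,4,6-tetrabromocyclohexa-2,5-dien-1-one, O=C1C(Br)=CC(Br)(Br)C=C1Br
Why: Bromonium-induced etherification with a mild Br+ donor: the C2 hydroxyl opens the bromonium ion at the tertiary C6 (Markovnikov, 6-endo) anti to bromine through a chair in which ring B is equatorial and the C2 methyl axial, so the C5–Br bond comes out equatorial, which is (5S), and the prenyl olefin is the only olefin present.

Step 21
Reactants: 29 silyl ether of the target
Product: 30 (2S,3S,5S)-5-bromo-2-[(1'S,3'R,4'R,6'R)-3'-bromo-4'-chloro-6'-hydroxy-4'-methylcyclohexyl]-2,6,6-trimethyloxan-3-yl acetate (CNP0166766.1)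
Conditions: HF (48 % aq.), MeCN, 0 °C to rt
Reagents that add atoms: none
Why: Acidic fluoride cleaves the hindered axial silyl ether without generating a basic alkoxide, so that acetate migration, elimination of HBr or HCl and displacement of the halides are avoided.

Compound list
1 | 2-[(tert-butyldimethylsilyl)oxy]acetaldehyde | CC(C)(C)[Si](C)(C)OCC=O | starting material
2 | ethyl 2-(triphenyl-λ5-phosphanylidene)propanoate | CCOC(=O)C(C)=P(c1ccccc1)(c1ccccc1)c1ccccc1 | starting material
3 | ethyl (E)-4-[(tert-butyldimethylsilyl)oxy]-2-methylbut-2-enoate | CCOC(=O)/C(C)=C/CO[Si](C)(C)C(C)(C)C | intermediate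
4 | (E)-4-[(tert-butyldimethylsilyl)oxy]-2-methylbut-2-en-1-ol | OC/C(C)=C/CO[Si](C)(C)C(C)(C)C | intermediate
5 | [(2R,3R)-3-{[(tert-butyldimethylsilyl)oxy]methyl}-2-methyloxiran-2-yl]methanol | OC[C@@]1(C)O[C@@H]1CO[Si](C)(C)C(C)(C)C | intermediate
6 | allylmagnesium bromide | C=CC[Mg]Br | starting material
7 | (2S,3S)-3-{[(tert-butyldimethylsilyl)oxy]methyl}-2-methylhex-5-ene-1,2-diol | OC[C@@](C)(O)[C@H](CO[Si](C)(C)C(C)(C)C)CC=C | intermediate
8 | tert-butyldimethylsilyl ether of (2S)-2-[(4S)-2,2,4-trimethyl-1,3-dioxolan-4-yl]pent-4-en-1-ol | CC1(C)OC[C@@](C)(O1)[C@H](CO[Si](C)(C)C(C)(C)C)CC=C | intermediate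
9 | (2S)-2-[(4S)-2,2,4-trimethyl-1,3-dioxolan-4-yl]pent-4-en-1-ol | CC1(C)OC[C@@](C)(O1)[C@H](CO)CC=C | intermediate
10 | (2R)-2-[(4S)-2,2,4-trimethyl-1,3-dioxolan-4-yl]pent-4-enal | CC1(C)OC[C@@](C)(O1)[C@H](C=O)CC=C | intermediate
11 | 2-methylallylmagnesium chloride | CC(=C)C[Mg]Cl | starting material
12 | diisopinocampheylborinate ester of 13 | CC1(C)OC[C@@](C)(O1)[C@H]([C@H](OB([C@H]1C[C@H]2C[C@@H]([C@@H]1C)C2(C)C)[C@H]1C[C@H]2C[C@@H]([C@@H]1C)C2(C)C)CC(C)=C)CC=C | intermediate
13 | (4R,5S)-2-methyl-5-[(4S)-2,2,4-trimethyl-1,3-dioxolan-4-yl]octa-1,7-dien-4-ol | CC1(C)OC[C@@](C)(O1)[C@H]([C@H](O)CC(C)=C)CC=C | intermediate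
14 | (4R,5S)-4-(tert-butyldimethylsilyloxy)-2-methyl-5-[(4S)-2,2,4-trimethyl-1,3-dioxolan-4-yl]octa-1,7-diene | CC1(C)OC[C@@](C)(O1)[C@H]([C@H](O[Si](C)(C)C(C)(C)C)CC(C)=C)CC=C | intermediate
15 | (4S)-4-[(1S,6R)-6-(tert-butyldimethylsilyloxy)-4-methylcyclohex-3-en-1-yl]-2,2,4-trimethyl-1,3-dioxolane | CC1(C)OC[C@@](C)(O1)[C@H]1CC=C(C)C[C@H]1O[Si](C)(C)C(C)(C)C | intermediate
16 | (1R,2S,4S,5R)-5-(tert-butyldimethylsilyloxy)-1-methyl-4-[(4S)-2,2,4-trimethyl-1,3-dioxolan-4-yl]cyclohexane-1,2-diol | CC1(C)OC[C@@](C)(O1)[C@H]1C[C@H](O)[C@](C)(O)C[C@H]1O[Si](C)(C)C(C)(C)C | intermediate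
17 | 3',4'-cyclic sulfite of 16 (mixture at sulfur) | CC1(C)OC[C@@](C)(O1)[C@H]1C[C@@H]2OS(=O)O[C@]2(C)C[C@H]1O[Si](C)(C)C(C)(C)C | intermediate
18 | 3',4'-cyclic sulfate of 16 | CC1(C)OC[C@@](C)(O1)[C@H]1C[C@@H]2OS(=O)(=O)O[C@]2(C)C[C@H]1O[Si](C)(C)C(C)(C)C | intermediate
19 | lithium salt of the C4' sulfate monoester of 20 | [Li+].CC1(C)OC[C@@](C)(O1)[C@H]1C[C@@H](Br)[C@](C)(OS(=O)(=O)[O-])C[C@H]1O[Si](C)(C)C(C)(C)C | intermediate
20 | (1R,2R,4S,5R)-2-bromo-5-(tert-butyldimethylsilyloxy)-1-methyl-4-[(4S)-2,2,4-trimethyl-1,3-dioxolan-4-yl]cyclohexan-1-ol | CC1(C)OC[C@@](C)(O1)[C@H]1C[C@@H](Br)[C@](C)(O)C[C@H]1O[Si](C)(C)C(C)(C)C | intermediate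
21 | (4S)-4-[(1'S,3'R,4'R,6'R)-3'-bromo-4'-chloro-4'-methyl-6'-(tert-butyldimethylsilyloxy)cyclohexyl]-2,2,4-trimethyl-1,3-dioxolane | CC1(C)OC[C@@](C)(O1)[C@H]1C[C@@H](Br)[C@](C)(Cl)C[C@H]1O[Si](C)(C)C(C)(C)C | intermediate
22 | (2S)-2-[(1'S,3'R,4'R,6'R)-3'-bromo-4'-chloro-4'-methyl-6'-(tert-butyldimethylsilyloxy)cyclohexyl]propane-1,2-diol | OC[C@@](C)(O)[C@H]1C[C@@H](Br)[C@](C)(Cl)C[C@H]1O[Si](C)(C)C(C)(C)C | intermediate
23 | (2S)-2-[(1'S,3'R,4'R,6'R)-3'-bromo-4'-chloro-4'-methyl-6'-(tert-butyldimethylsilyloxy)cyclohexyl]-2-hydroxypropanal | O=C[C@@](C)(O)[C@H]1C[C@@H](Br)[C@](C)(Cl)C[C@H]1O[Si](C)(C)C(C)(C)C | intermediate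
24 | allyltributylstannane | C=CC[Sn](CCCC)(CCCC)CCCC | starting material
25 | (2S,3S)-2-[(1'S,3'R,4'R,6'R)-3'-bromo-4'-chloro-4'-methyl-6'-(tert-butyldimethylsilyloxy)cyclohexyl]hex-5-ene-2,3-diol | C=CC[C@H](O)[C@@](C)(O)[C@H]1C[C@@H](Br)[C@](C)(Cl)C[C@H]1O[Si](C)(C)C(C)(C)C | intermediate
26 | 2-methylbut-2-ene | CC=C(C)C | starting material
27 | (2S,3S)-2-[(1'S,3'R,4'R,6'R)-3'-bromo-4'-chloro-4'-methyl-6'-(tert-butyldimethylsilyloxy)cyclohexyl]-6-methylhept-5-ene-2,3-diol | CC(C)=CC[C@H](O)[C@@](C)(O)[C@H]1C[C@@H](Br)[C@](C)(Cl)C[C@H]1O[Si](C)(C)C(C)(C)C | intermediate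
28 | (2S,3S)-2-[(1'S,3'R,4'R,6'R)-3'-bromo-4'-chloro-4'-methyl-6'-(tert-butyldimethylsilyloxy)cyclohexyl]-2-hydroxy-6-methylhept-5-en-3-yl acetate | CC(C)=CC[C@H](OC(C)=O)[C@@](C)(O)[C@H]1C[C@@H](Br)[C@](C)(Cl)C[C@H]1O[Si](C)(C)C(C)(C)C | intermediate
29 | (2S,3S,5S)-5-bromo-2-[(1'S,3'R,4'R,6'R)-3'-bromo-4'-chloro-4'-methyl-6'-(tert-butyldimethylsilyloxy)cyclohexyl]-2,6,6-trimethyloxan-3-yl acetate | CC(=O)O[C@H]1C[C@H](Br)C(C)(C)O[C@@]1(C)[C@H]1C[C@@H](Br)[C@](C)(Cl)C[C@H]1O[Si](C)(C)C(C)(C)C | intermediate
30 | (2S,3S,5S)-5-bromo-2-[(1'S,3'R,4'R,6'R)-3'-bromo-4'-chloro-6'-hydroxy-4'-methylcyclohexyl]-2,6,6-trimethyloxan-3-yl acetate | CC(=O)O[C@H]1C[C@H](Br)C(C)(C)O[C@@]1(C)[C@H]1C[C@@H](Br)[C@](C)(Cl)C[C@H]1O | target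

Total step count: 21. Longest linear sequence: 21 steps (1 to 30); all other partners are bought.

Steps most likely to fail

**Step 14 (tertiary chloride).** Ionisation at C4' may end in proton loss instead of chloride capture. Chloride may also enter the bridged ion at C3' rather than at C4'. Fallback: steps 11 to 14 are left out, and olefin 15 is treated with N-bromosuccinimide and ClTi(OiPr)3 in hexane/CH2Cl2 at −20 °C. This is an intermolecular anti bromochlorination that puts chloride on the tertiary carbon. The axial line along which chloride must reach C4' in the diaxial mode is syn-axial to the C6' OTBS. A usable share of 21 is therefore expected beside the diaxial trans adduct F1. F1 is separated and returned to 15 with Zn in AcOH/Et2O. This fallback sets out from 15 and comes back at 21.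

**Step 13 (bromide at C3').** Substitution next to the fully substituted C4' may be slow. Ionisation of the tertiary C4'–O bond and elimination could then take over. Fallback: bromine is brought to C3' by migration instead of by substitution.
- Olefin 15 is epoxidised with m-chloroperbenzoic acid on the same open lower face to give the epoxide F2.
- Pyridine hydrobromide in CH2Cl2 opens F2 in the diaxial, Markovnikov sense to the C4' bromide C3' alcohol F3.
- The chloroenamine of step 14 activates the axial C3' hydroxyl, which the antiperiplanar bromine expels.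
- The same upper-face bridged ion as in step 14 results and takes up chloride at C4'.

This fallback sets out from 15 and comes back at 21.

**Step 20 (ring A).** Closure may go through the 5-exo mode at C5, the acetate carbonyl may take part, or conversion of the hindered tertiary hydroxyl may be low. Fallback: 28 is cyclised with Hg(O2CCF3)2 in MeNO2 at 0 °C. This oxymercuration is reversible, so the Markovnikov six-membered ether can accumulate. The product is exchanged with aqueous KBr to the alkylmercury bromide F4. Bromodemercuration with Br2/LiBr in pyridine then replaces mercury by bromine with retention at C5. This fallback sets out from 28 and comes back at 29.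

Further compounds
F1 | step 14 | (4S)-4-[(1'S,3'S,4'S,6'R)-3'-bromo-4'-chloro-4'-methyl-6'-(tert-butyldimethylsilyloxy)cyclohexyl]-2,2,4-trimethyl-1,3-dioxolane (diaxial trans adduct) | CC1(C)OC[C@@](C)(O1)[C@H]1C[C@H](Br)[C@@](C)(Cl)C[C@H]1O[Si](C)(C)C(C)(C)C
F2 | step 13 | 3',4'-epoxide of 15 on the lower face (3'S,4'R) | CC1(C)OC[C@@](C)(O1)[C@H]1C[C@@H]2O[C@]2(C)C[C@H]1O[Si](C)(C)C(C)(C)C
F3 | step 13 | diaxial bromohydrin with Br on C4' (upper face) and OH on C3' (lower face) (3'S,4'S) | CC1(C)OC[C@@](C)(O1)[C@H]1C[C@H](O)[C@@](C)(Br)C[C@H]1O[Si](C)(C)C(C)(C)C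
F4 | step 20 | (5S)-C5 bromomercurio analogue of 29 | CC(=O)O[C@H]1C[C@H]([Hg]Br)C(C)(C)O[C@@]1(C)[C@H]1C[C@@H](Br)[C@](C)(Cl)C[C@H]1O[Si](C)(C)C(C)(C)C
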